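Ring A (flavone numbering) is a phloroglucinol with oxygens on C5, C7 and C8a, and its C8 carries a quaternary carbon. The route rests on making the C8–C8a bond (equivalent to C7–C8 at that stage) by an intramolecular Claisen condensation of an open-chain 3,5-dioxoester, methyl 7,7-dimethyl-3,5-dioxonon-8-enoate. This chain already holds the 1,1-dimethylallyl group beside the methylene that becomes C8. One operation closes the carbocycle and aromatises it to 2-(1,1-dimethylallyl)phloroglucinol, whose two free ring carbons are equivalent. Directed lithiation then brings in the acetyl group without a Lewis acid, selective acetal protection leaves only the hydroxyl beside the tert-alkyl group free, and a chalcone/oxidative cyclisation sequence with a prenylated ring B aldehyde builds ring C.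

Key step: step 2

Assumption: the target has no stereocentre, and the E geometry of chalcone 16 is consumed when ring C forms. Steps that use NaH, n-BuLi or NaOMe are taken to end with an aqueous HCl work-up, so sodium and lithium leave as their chlorides.

Step 1
Reactants: 1 methyl acetoacetate; 2 methyl 3,3-dimethylpent-4-enoate
Product: 4 methyl 7,7-dimethyl-3,5-dioxonon-8-enoate, via methyl acetoacetate dianion 3 (not isolated)
Conditions: 1 (2.2 equiv per 2), NaH, THF, 0 °C; n-BuLi, 0 °C; then 2, 0 °C to rt; aq. HCl
Reagents that add atoms: none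
Why: Claisen-type acylation of the acetoacetate dianion at its terminal, more nucleophilic carbon by the ester; the second equivalent of dianion takes up the acidic proton of the product so that the acylation can run to completion.

Step 2
Reactants: 4 methyl 7,7-dimethyl-3,5-dioxonon-8-enoate
Product: 5 2-(2-methylbut-3-en-2-yl)benzene-1,3,5-triol
Conditions: NaOMe (5 equiv), MeOH, 110 °C (sealed vessel), Ar; then 1 M HCl, 0 °C, to pH 4
Reagents that add atoms: none
Why: Methoxide deprotonates the chain reversibly; the small equilibrium share of the dienolate with a carbanion at C6 (the methylene between the C5 ketone and the quaternary carbon) adds to the C1 ester carbonyl, methoxide leaves, and the cyclohexane-1,3,5-trione enolises three times to the arene, whose phenoxide is withdrawn from all equilibria. The closest known reaction type is the Claisen (Dieckmann-like) closure of 5-oxo and 3,5-dioxo esters to cyclohexane-1,3-diones and phloroglucinols. The one ring is closed in a 6-(enolendo)-exo-trig mode, a favoured mode because the enolate double bond lies inside the forming six-membered ring. No stereocentre is created. The step needs carbon acylation to prevail over oxygen acylation: should the C5 enol oxygen attack the ester, the resulting enol lactone would be reopened by methoxide whereas aromatisation is irreversible, and no other carbon of the chain can reach a carbonyl through a five- or six-membered transition state. The hindered nucleophilic carbon is the weak point, which is why excess base and heat are specified and air is excluded to protect the electron-rich product.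

Step 3
Reactants: 5 2-(2-methylbut-3-en-2-yl)benzene-1,3,5-triol
Product: 6 1,3,5-tris(methoxymethoxy)-2-(2-methylbut-3-en-2-yl)benzene
Conditions: NaH (3.6 equiv), MOMCl (3.6 equiv), DMF, 0 °C to rt
Reagents that add atoms: chloromethyl methyl ether, COCCl
Why: O-alkylation of the three phenoxides by the hard chloromethyl ether (Williamson ether synthesis) masks the acidic protons and provides the acetal directing groups for the next step.

Step 4
Reactants: 6 1,3,5-tris(methoxymethoxy)-2-(2-methylbut-3-en-2-yl)benzene; 7 N-methoxy-N-methylacetamide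
Product: 10 1-[2,4,6-trihydroxy-3-(2-methylbut-3-en-2-yl)phenyl]ethanone, via aryllithium 8 (not isolated), via tris(methoxymethyl) ketone 9 (not isolated)
Conditions: n-BuLi, THF, 0 °C; 7, −78 °C to rt; then HCl (ca. 2 M), MeOH, 45 °C
Reagents that add atoms: none
Why: A ring proton between two acetal oxygens is removed by directed ortho-metalation (both remaining ring protons are equivalent), the aryllithium gives the ketone by Weinreb ketone synthesis without any Lewis acid that could ionise the tert-allyl group, and methanolic HCl then cleaves the three acetals.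

Step 5
Reactants: 10 1-[2,4,6-trihydroxy-3-(2-methylbut-3-en-2-yl)phenyl]ethanone
Product: 11 1-[2-hydroxy-4,6-bis(methoxymethoxy)-3-(2-methylbut-3-en-2-yl)phenyl]ethanone
Conditions: MOMCl (2.2 equiv), i-Pr2NEt, CH2Cl2, 0 °C to rt
Reagents that add atoms: chloromethyl methyl ether, COCCl
Why: Williamson-type acetalisation is expected at the para hydroxyl and at the chelated ortho hydroxyl next to a ring proton, whereas the ortho hydroxyl wedged between the acetyl and the tert-alkyl group is hydrogen-bonded and flanked on both sides and should stay free.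

Step 6
Reactants: 12 3-bromo-4,5-dihydroxybenzaldehyde
Product: 13 3-bromo-4,5-bis(methoxymethoxy)benzaldehyde
Conditions: MOMCl (2.5 equiv), i-Pr2NEt, CH2Cl2, 0 °C to rt
Reagents that add atoms: chloromethyl methyl ether, COCCl
Why: Williamson-type acetalisation of both catechol hydroxyls, needed because free phenols would interfere with the coupling and with the aldol step.

Step 7
Reactants: 13 3-bromo-4,5-bis(methoxymethoxy)benzaldehyde; 14 tributyl(3-methylbut-2-en-1-yl)stannane
Product: 15 3,4-bis(methoxymethoxy)-5-(3-methylbut-2-en-1-yl)benzaldehyde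
Conditions: Pd(PPh3)4 (5 mol %), DMF, 100 °C
Reagents that add atoms: none
Why: Migita–Kosugi–Stille coupling under zerovalent palladium catalysis; the allylstannane should transfer its unsubstituted terminus and give the linear prenyl arene, and the aldehyde and acetals are inert.

Step 8
Reactants: 11 1-[2-hydroxy-4,6-bis(methoxymethoxy)-3-(2-methylbut-3-en-2-yl)phenyl]ethanone; 15 3,4-bis(methoxymethoxy)-5-(3-methylbut-2-en-1-yl)benzaldehyde
Product: 16 (E)-1-[2-hydroxy-4,6-bis(methoxymethoxy)-3-(2-methylbut-3-en-2-yl)phenyl]-3-[3,4-bis(methoxymethoxy)-5-(3-methylbut-2-en-1-yl)phenyl]prop-2-en-1-one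
Conditions: KOH, EtOH/H2O, rt
Reagents that add atoms: none
Why: Claisen–Schmidt aldol condensation of the methyl ketone enolate with the non-enolisable aldehyde, followed by E1cB dehydration, should give the thermodynamically preferred E enone.

Step 9
Reactants: 16 (E)-1-[2-hydroxy-4,6-bis(methoxymethoxy)-3-(2-methylbut-3-en-2-yl)phenyl]-3-[3,4-bis(methoxymethoxy)-5-(3-methylbut-2-en-1-yl)phenyl]prop-2-en-1-one
Product: 17 3-hydroxy-5,7-bis(methoxymethoxy)-2-[3,4-bis(methoxymethoxy)-5-(3-methylbut-2-en-1-yl)phenyl]-8-(2-methylbut-3-en-2-yl)-4H-chromen-4-one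
Conditions: 30% H2O2, 2 M NaOH, MeOH/THF, 0 °C to rt
Reagents that add atoms: hydrogen peroxide, OO
Why: Algar–Flynn–Oyamada oxidation: the hydroperoxide anion attacks only the electron-poor enone, the isolated vinyl and prenyl alkenes and the acetals are inert to alkaline peroxide, and because the only free phenol is the one beside the tert-alkyl group, ring C must close through it and the substituent is fixed at C8.

Step 10
Reactants: 17 3-hydroxy-5,7-bis(methoxymethoxy)-2-[3,4-bis(methoxymethoxy)-5-(3-methylbut-2-en-1-yl)phenyl]-8-(2-methylbut-3-en-2-yl)-4H-chromen-4-one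
Product: 18 2-[3,4-dihydroxy-5-(3-methylbut-2-en-1-yl)phenyl]-3,5,7-trihydroxy-8-(2-methylbut-3-en-2-yl)-4H-chromen-4-one (CNP0196880.0)
Conditions: 3 M HCl, MeOH/THF, 45 °C
Reagents that add atoms: none
Why: Acid-catalysed methanolysis of the four aryl methoxymethyl ethers, under conditions mild enough that the prenyl and 1,1-dimethylallyl alkenes should not be protonated and the chromone should not ring-open.

Compound list
1 | methyl acetoacetate | COC(=O)CC(C)=O | starting material
2 | methyl 3,3-dimethylpent-4-enoate | COC(=O)CC(C)(C)C=C | starting material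
3 | methyl acetoacetate dianion (sodium lithium salt) | COC(=O)[CH-]C(=O)[CH2-].[Na+].[Li+] | intermediate
4 | methyl 7,7-dimethyl-3,5-dioxonon-8-enoate | COC(=O)CC(=O)CC(=O)CC(C)(C)C=C | intermediate
5 | 2-(2-methylbut-3-en-2-yl)benzene-1,3,5-triol | C=CC(C)(C)c1c(O)cc(O)cc1O | intermediate
6 | 1,3,5-tris(methoxymethoxy)-2-(2-methylbut-3-en-2-yl)benzene | C=CC(C)(C)c1c(OCOC)cc(OCOC)cc1OCOC | intermediate
7 | N-methoxy-N-methylacetamide | CC(=O)N(C)OC | starting material
8 | [2,4,6-tris(methoxymethoxy)-3-(2-methylbut-3-en-2-yl)phenyl]lithium | [Li]c1c(OCOC)cc(OCOC)c(C(C)(C)C=C)c1OCOC | intermediate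
9 | 1-[2,4,6-tris(methoxymethoxy)-3-(2-methylbut-3-en-2-yl)phenyl]ethanone | CC(=O)c1c(OCOC)cc(OCOC)c(C(C)(C)C=C)c1OCOC | intermediate
10 | 1-[2,4,6-trihydroxy-3-(2-methylbut-3-en-2-yl)phenyl]ethanone | CC(=O)c1c(O)cc(O)c(C(C)(C)C=C)c1O | intermediate
11 | 1-[2-hydroxy-4,6-bis(methoxymethoxy)-3-(2-methylbut-3-en-2-yl)phenyl]ethanone | CC(=O)c1c(OCOC)cc(OCOC)c(C(C)(C)C=C)c1O | intermediate
12 | 3-bromo-4,5-dihydroxybenzaldehyde | O=Cc1cc(O)c(O)c(Br)c1 | starting material
13 | 3-bromo-4,5-bis(methoxymethoxy)benzaldehyde | O=Cc1cc(OCOC)c(OCOC)c(Br)c1 | intermediate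
14 | tributyl(3-methylbut-2-en-1-yl)stannane | CCCC[Sn](CCCC)(CCCC)CC=C(C)C | starting material
15 | 3,4-bis(methoxymethoxy)-5-(3-methylbut-2-en-1-yl)benzaldehyde | O=Cc1cc(OCOC)c(OCOC)c(CC=C(C)C)c1 | intermediate
16 | (E)-1-[2-hydroxy-4,6-bis(methoxymethoxy)-3-(2-methylbut-3-en-2-yl)phenyl]-3-[3,4-bis(methoxymethoxy)-5-(3-methylbut-2-en-1-yl)phenyl]prop-2-en-1-one | O=C(/C=C/c1cc(OCOC)c(OCOC)c(CC=C(C)C)c1)c1c(OCOC)cc(OCOC)c(C(C)(C)C=C)c1O | intermediate
17 | 3-hydroxy-5,7-bis(methoxymethoxy)-2-[3,4-bis(methoxymethoxy)-5-(3-methylbut-2-en-1-yl)phenyl]-8-(2-methylbut-3-en-2-yl)-4H-chromen-4-one | C=CC(C)(C)c1c(OCOC)cc(OCOC)c2c(=O)c(O)c(-c3cc(OCOC)c(OCOC)c(CC=C(C)C)c3)oc12 | intermediate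
18 | 2-[3,4-dihydroxy-5-(3-methylbut-2-en-1-yl)phenyl]-3,5,7-trihydroxy-8-(2-methylbut-3-en-2-yl)-4H-chromen-4-one | C=CC(C)(C)c1c(O)cc(O)c2c(=O)c(O)c(-c3cc(O)c(O)c(CC=C(C)C)c3)oc12 | target

Total step count: 10
Longest linear sequence: 8 steps (steps 1, 2, 3, 4, 5, 8, 9, 10)

Steps most likely to fail

Step 2 (key step). The hindered carbanion may fail to add to the ester, so that the chain is diverted into lactonisation or is cut by retro-Claisen attack of methoxide on the diketone. Fallback: ring A is not folded from a chain but taken from a preformed arene, and the quaternary carbon is attached by an aromatic Claisen rearrangement. Because this replaces steps 1 and 2 together, it cannot set out from a compound of the route; it sets out from commercial phloroglucinol (Oc1cc(O)cc(O)c1) and comes back to the route at compound 6. Phloroglucinol is bis-protected with MOMCl and i-Pr2NEt to 3,5-bis(methoxymethoxy)phenol F1, which is separated from the mono- and tris-ethers. F1 is alkylated with prenyl bromide (K2CO3, acetone) to 1,3-bis(methoxymethoxy)-5-[(3-methylbut-2-en-1-yl)oxy]benzene F2. Heating F2 in N,N-diethylaniline at about 180 °C should deliver the dimethyl-substituted allyl terminus to the ortho carbon by a [3,3] shift and give 3,5-bis(methoxymethoxy)-2-(2-methylbut-3-en-2-yl)phenol F3. NaH and MOMCl then convert F3 into 6.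

Step 9. Closure of the oxidised chalcone at the α-carbon instead of the β-carbon (aurone formation), which a 6'-alkoxy group favours, may compete with flavonol formation. Fallback: ring C is built through a 1,3-diketone of the Baker–Venkataraman type and C3 is hydroxylated afterwards. It sets out from ketone 11 and aldehyde 15 and comes back at compound 17. Aldehyde 15 is oxidised (NaClO2, NaH2PO4, 2-methylbut-2-ene, t-BuOH/H2O; Pinnick oxidation) to 3,4-bis(methoxymethoxy)-5-(3-methylbut-2-en-1-yl)benzoic acid F4. The acid is converted under neutral conditions with 1-chloro-N,N,2-trimethylprop-1-en-1-amine into 3,4-bis(methoxymethoxy)-5-(3-methylbut-2-en-1-yl)benzoyl chloride F5. Ketone 11 is treated with LiN(SiMe3)2 (3 equiv, THF, −78 °C) and C-aroylated with F5 to 1-[2-hydroxy-4,6-bis(methoxymethoxy)-3-(2-methylbut-3-en-2-yl)phenyl]-3-[3,4-bis(methoxymethoxy)-5-(3-methylbut-2-en-1-yl)phenyl]propane-1,3-dione F6. Cyclodehydration under buffered conditions (NaOAc, AcOH, 80 °C) should give 5,7-bis(methoxymethoxy)-2-[3,4-bis(methoxymethoxy)-5-(3-methylbut-2-en-1-yl)phenyl]-8-(2-methylbut-3-en-2-yl)-4H-chromen-4-one F7. Lithiation of F7 at C3 (LiN(i-Pr)2, THF, −78 °C), trapping with B(OMe)3 and oxidation with H2O2 then give 17.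

Step 1. Proton transfer from the product and from the ester to the dianion may stop the acylation early. Fallback: the acylating partner is changed to a Weinreb amide, whose chelated tetrahedral adduct should not release the acidic dioxoester before work-up. It sets out from ester 2 and comes back at compound 4. Ester 2 is converted with MeNHOMe·HCl and i-PrMgCl (THF, −20 °C) into N-methoxy-N,3,3-trimethylpent-4-enamide F8. F8 is added to dianion 3 (THF, 0 °C), and acidic work-up gives 4.

Further compounds
F1 | step 2 | 3,5-bis(methoxymethoxy)phenol | COCOc1cc(O)cc(OCOC)c1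
F2 | step 2 | 1,3-bis(methoxymethoxy)-5-[(3-methylbut-2-en-1-yl)oxy]benzene | COCOc1cc(OCC=C(C)C)cc(OCOC)c1
F3 | step 2 | 3,5-bis(methoxymethoxy)-2-(2-methylbut-3-en-2-yl)phenol | C=CC(C)(C)c1c(O)cc(OCOC)cc1OCOC
F4 | step 9 | 3,4-bis(methoxymethoxy)-5-(3-methylbut-2-en-1-yl)benzoic acid | OC(=O)c1cc(OCOC)c(OCOC)c(CC=C(C)C)c1
F5 | step 9 | 3,4-bis(methoxymethoxy)-5-(3-methylbut-2-en-1-yl)benzoyl chloride | ClC(=O)c1cc(OCOC)c(OCOC)c(CC=C(C)C)c1
F6 | step 9 | 1-[2-hydroxy-4,6-bis(methoxymethoxy)-3-(2-methylbut-3-en-2-yl)phenyl]-3-[3,4-bis(methoxymethoxy)-5-(3-methylbut-2-en-1-yl)phenyl]propane-1,3-dione | O=C(CC(=O)c1cc(OCOC)c(OCOC)c(CC=C(C)C)c1)c1c(OCOC)cc(OCOC)c(C(C)(C)C=C)c1O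
F7 | step 9 | 5,7-bis(methoxymethoxy)-2-[3,4-bis(methoxymethoxy)-5-(3-methylbut-2-en-1-yl)phenyl]-8-(2-methylbut-3-en-2-yl)-4H-chromen-4-one | C=CC(C)(C)c1c(OCOC)cc(OCOC)c2c(=O)cc(-c3cc(OCOC)c(OCOC)c(CC=C(C)C)c3)oc12
F8 | step 1 | N-methoxy-N,3,3-trimethylpent-4-enamide | CON(C)C(=O)CC(C)(C)C=C
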